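The ratio of nucleophile charged to electrophile charged, which I called the cover, was 1.10 in violet and grey, so the electrophile was the limiting reagent by charge.

| flask | electrophile | nucleophile | free base | remark | time |
|---|---|---|---|---|---|
| epsilon | 0.059 M (fed, over 25 s) | 0.0649 M | 0.13 M | run made earlier |  |
| eta | 0.059 M (fed, over 25 s) | 0.0649 M | 0.11 M | run made earlier |  |
| violet | 0.059 M (fed, over 25 s) | 0.0649 M | 0.120 M |  | 3.0 min |
| grey | 0.059 M (fed, over 25 s) | 0.0649 M | 0.150 M |  | 3.0 min |

| run | time / s | electrophile / % | target / % |
|---|---|---|---|
| epsilon | 20.0 | 57.9 | 22.7 |
| epsilon | 40.0 | 51.2 | 42.7 |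
| epsilon | 50.0 | 44.3 | 47.9 |
| epsilon | 80.0 | 29.9 | 54.2 |
| epsilon | 90.0 | 28.2 | 57.5 |
| eta | 20.0 | 57.3 | 22.0 |
| eta | 40.0 | 52.1 | 44.8 |
| eta | 50.0 | 44.4 | 48.5 |
| eta | 80.0 | 32.6 | 56.3 |
| eta | 90.0 | 28.9 | 56.7 |

(each reading ± 1 percentage point)

- part of the electrophile that has reacted at the end, violet
- part of the electrophile that has reacted at the end, grey
- what raising the concentration of free base from its lowest to its highest value here does to the part of the electrophile that has reacted (changes below 5 percentage points count as none) (no change / it rises / it falls)

I went through the given numbers by what an error in each would cost. Free base needed little care: from eta to epsilon the last electrophile reading moved by 0.7 percentage points, less than the scatter of 1 point, though grey lay beyond both runs. The feed needed little care too, since it took 25 s of the 3.0 min. The cover needed care, since neither run varied it and it cleared one by 0.100. I assumed one nucleophile per target, which holds target at or below the cover. With the electrophile charge held fixed, a cover above one set no cap on target short of that charge, and a cover below one capped target at the cover.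

So I extrapolated. Epsilon's electrophile decayed at a read 0.0113 s⁻¹ between 50.0 s and 90.0 s. Held to 3.0 min, that put the electrophile remaining at 10.2%, so my own estimate was 89.8% reacted for violet and grey.

The forecast gave less: 86% for violet (81% to 91%), 86% for grey (80% to 92%), and no change, on the ground that “Runs at 0.11 and 0.13 M free base agree within the 1-point noise”.

The flasks gave 86.3% for violet and 87.4% for grey, a change of 1.1 points, so no change.

    electrophile + target → side product (k = 0.0784 L mol⁻¹ s⁻¹)
    acid set free + free base ⇌ salt of the base, settled at all times (K = 8530 L mol⁻¹)
    nucleophile + acid set free ⇌ protonated nucleophile, settled at all times (K = 56000 L mol⁻¹)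
    free base + target → over-reaction product (k = 0.00288 L mol⁻¹ s⁻¹)
    electrophile + nucleophile → acid set free + target (k = 0.658 L mol⁻¹ s⁻¹)

Grey's target stood at 61.5% at 3.00 min, below its cover of 110%. I then took the neighbour of grey charged with 0.016 M of nucleophile, whose cover was 27.1%, below one, so that figure was the cap on its target. That flask made 16.0% target by 3.00 min. Its reacted part, 35.1%, stood above the cover, with 18.0% in side product, where each unit holds two of electrophile, and 1.07% in over-reaction product. Unbound electrophile left in that neighbour came to 65%.

The numbers in the tables stem from a simulated flask from invented constants; scatter was added.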